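The benzene ring of the coumarin (C4a, C5, C6, C7, C8, C8a) is disconnected at C4a–C8a and traced to a squarate-derived cyclobutenone. That ring carries para oxygens at C6 and C8a, the side-chain ether at C7 and carbon at C4a, the exact pattern of a hydroquinone monomethyl ether. Heating precursor 17, a cyclobut-2-enone with the silyl-protected (R,E) side chain as its 3-enol ether, a 4-methoxy group and a 4-[(E)-3,3-diethoxypropenyl] arm, should open and reclose it in one operation to phenol 18 with all four substituents placed. The lone stereocentre comes from (R)-5-oxotetrahydrofuran-2-carboxylic acid; Bestmann lactonisation and desilylation finish.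

Key step: step 11

Remark: by CIP analysis the target is R at C4' and E at C2'=C3', and compounds 17 and 18 carry the same descriptors. (R)-5-Oxotetrahydrofuran-2-carboxylic acid (the lactone acid of D-glutamic acid) is assumed to be commercially available.

Step 1
Reactants: 1 (R)-5-oxotetrahydrofuran-2-carboxylic acid
Product: 2 (R)-N-methoxy-N-methyl-5-oxotetrahydrofuran-2-carboxamide
Conditions: MeNH(OMe)·HCl, EDC·HCl, N-methylmorpholine, CH2Cl2, 0 °C to rt
Reagents that add atoms: N,O-dimethylhydroxylamine hydrochloride, CNOC.Cl
Why: Carbodiimide-mediated amide coupling to the Weinreb amide proceeds on the free acid without touching the lactone, and an alpha-acyloxy acid has no oxazolone pathway, so the R centre taken from the chiral pool is retained.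

Step 2
Reactants: 2 (R)-N-methoxy-N-methyl-5-oxotetrahydrofuran-2-carboxamide
Product: 3 (3R)-3,6-dihydroxy-6-methylheptan-2-one
Conditions: MeMgBr (4.5 equiv), THF, −78 °C to rt; aq. NH4Cl
Reagents that add atoms: methylmagnesium bromide, C[Mg]Br
Why: Grignard addition in which the Weinreb amide halts at its magnesium-chelated tetrahedral adduct and releases the methyl ketone only on quench, while the lactone consumes two methyl groups to give the tertiary carbinol; the stereocentre is not epimerised because no free ketone exists while base is present.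

Step 3
Reactants: 3 (3R)-3,6-dihydroxy-6-methylheptan-2-one
Product: 4 (3R)-6-methyl-3,6-bis(triethylsilyloxy)heptan-2-one
Conditions: Et3SiOTf (2.4 equiv), 2,6-lutidine, CH2Cl2, −78 to −20 °C
Reagents that add atoms: triethylsilyl trifluoromethanesulfonate, CC[Si](CC)(CC)OS(=O)(=O)C(F)(F)F
Why: Silyl triflate with a hindered pyridine base silylates the secondary and the tertiary hydroxyl in one operation at low temperature, conditions that do not enolise the ketone, and silylation draws any cyclic hemiketal form back to the open chain.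

Step 4
Reactants: 4 (3R)-6-methyl-3,6-bis(triethylsilyloxy)heptan-2-one
Product: 5 ethyl (2E,4R)-3,7-dimethyl-4,7-bis(triethylsilyloxy)oct-2-enoate
Conditions: (EtO)2P(O)CH2CO2Et (1.5 equiv), NaH (1.4 equiv), THF, 0 to 40 °C
Reagents that add atoms: triethyl phosphonoacetate, CCOC(=O)CP(=O)(OCC)OCC
Why: Horner–Wadsworth–Emmons olefination of a methyl ketone whose other substituent is a bulky alpha-silyloxy carbon places the ester trans to that carbon, which sets the E trisubstituted alkene, and a stabilised phosphonate anion kept in excess over NaH is too weak a base to enolise toward the stereocentre.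

Step 5
Reactants: 5 ethyl (2E,4R)-3,7-dimethyl-4,7-bis(triethylsilyloxy)oct-2-enoate
Product: 6 (2E,4R)-3,7-dimethyl-4,7-bis(triethylsilyloxy)oct-2-en-1-ol
Conditions: i-Bu2AlH (2.3 equiv), CH2Cl2, −78 °C; aq. KNaC4H4O6 (potassium sodium tartrate)
Reagents that add atoms: none
Why: Low-temperature reduction of the conjugated ester with a dialkylaluminium hydride gives the allylic alcohol by two 1,2-hydride deliveries and leaves alkene geometry, silyl ethers and stereocentre untouched.

Step 6
Reactants: 7 diisopropyl squarate
Product: 9 3-isopropoxycyclobut-3-ene-1,2-dione (isopropyl semisquarate), via hydroxycyclobutenone 8 (not isolated)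
Conditions: LiAlH(OtBu)3, THF, −78 to 0 °C; then 12 M HCl (cat.), CH2Cl2, rt on the crude carbinol
Reagents that add atoms: none
Why: A bulky alkoxyaluminium hydride reduces one squarate carbonyl only, and acid then expels isopropanol from the resulting hydroxy enol ether with carbonyl transposition, which is the established hydride route to semisquarates.

Step 7
Reactants: 9 3-isopropoxycyclobut-3-ene-1,2-dione
Product: 10 3-hydroxycyclobut-3-ene-1,2-dione (semisquaric acid)
Conditions: 2 M aq. HCl, rt; evaporate, dry by toluene azeotrope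
Reagents that add atoms: water, O
Why: Acid hydrolysis of a vinylogous ester by addition–elimination of water at C3 gives the strongly acidic vinylogous carboxylic acid, isolated by evaporation.

Step 8
Reactants: 10 3-hydroxycyclobut-3-ene-1,2-dione; 6 (2E,4R)-3,7-dimethyl-4,7-bis(triethylsilyloxy)oct-2-en-1-ol
Product: 12 3-{[(2E,4R)-3,7-dimethyl-4,7-bis(triethylsilyloxy)oct-2-en-1-yl]oxy}cyclobut-3-ene-1,2-dione, via semisquaric chloride 11 (not isolated)
Conditions: 10 (1.5 equiv), (COCl)2, DMF (cat.), CH2Cl2, 0 °C to rt, Ar purge; then added to 6, 2,6-lutidine, CH2Cl2, −40 to 0 °C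
Reagents that add atoms: none
Why: Vilsmeier-type activation converts the vinylogous acid into its chloride in the way squaric acid gives its dichloride, and the primary allylic alcohol then substitutes chloride at the sp2 carbon by addition–elimination, the hindered base keeping HCl away from the silyl ethers.

Step 9
Reactants: 13 3,3-diethoxyprop-1-yne
Product: 14 (E)-tributyl(3,3-diethoxyprop-1-en-1-yl)stannane
Conditions: Bu3SnH (1.1 equiv), AIBN (cat.), neat, 80 °C; E isomer separated on Et3N-deactivated SiO2
Reagents that add atoms: tributyltin hydride, CCCC[SnH](CCCC)CCCC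
Why: Radical-chain hydrostannation puts tin on the terminal carbon, and reversible stannyl-radical addition under these conditions funnels the product toward the more stable E alkene.

Step 10
Reactants: 14 (E)-tributyl(3,3-diethoxyprop-1-en-1-yl)stannane; 12 3-{[(2E,4R)-3,7-dimethyl-4,7-bis(triethylsilyloxy)oct-2-en-1-yl]oxy}cyclobut-3-ene-1,2-dione
Product: 17 4-[(1E)-3,3-diethoxyprop-1-en-1-yl]-3-{[(2E,4R)-3,7-dimethyl-4,7-bis(triethylsilyloxy)oct-2-en-1-yl]oxy}-4-methoxycyclobut-2-en-1-one (both C4 epimers), via alkenyllithium 15 (not isolated), via lithium alkoxide 16 (not isolated)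
Conditions: 14 (1.3 equiv), n-BuLi (1.2 equiv), THF, −78 °C; 12, −78 °C; MeOTf (2.5 equiv), −78 to 0 °C; aq. NaHCO3
Reagents that add atoms: methyl trifluoromethanesulfonate, COS(=O)(=O)C(F)(F)F
Why: Tin–lithium exchange gives a configurationally stable E alkenyllithium that adds 1,2 to the ketone-like carbonyl next to the alkoxy-bearing carbon, the other carbonyl being a deactivated vinylogous ester, and the tertiary lithium alkoxide is O-methylated in the same flask by methyl triflate; the new quaternary carbon forms as both epimers, which does not matter because step 11 makes it aromatic.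

Step 11
Reactants: 17 4-[(1E)-3,3-diethoxyprop-1-en-1-yl]-3-{[(2E,4R)-3,7-dimethyl-4,7-bis(triethylsilyloxy)oct-2-en-1-yl]oxy}-4-methoxycyclobut-2-en-1-one
Product: 18 2-(diethoxymethyl)-5-{[(2E,4R)-3,7-dimethyl-4,7-bis(triethylsilyloxy)oct-2-en-1-yl]oxy}-4-methoxyphenol
Conditions: PhMe (0.01 M, degassed), 110 °C, Ar, base-washed glassware; concentrate
Reagents that add atoms: none
Why: Thermal conrotatory 4π opening of the cyclobutenone C1–C4 bond (future C8a–C6) gives a dienylketene in which the 4-methoxy donor has rotated outward, so the propenyl arm lies cis to the ketene and a disrotatory 6π electrocyclisation joins the ketene carbon to the acetal-bearing alkene terminus (new C4a–C8a bond), closing the carbocycle as a cyclohexa-2,4-dienone that enolises to phenol 18. The closest known reaction type is the Moore-type thermal ring expansion of 4-alkenyl-4-alkoxycyclobutenones to hydroquinone monoethers. The one ring formed closes by 6π electrocyclisation, so the substitution pattern follows only from the connectivity of the four-membered ring: methoxy at C6, side-chain ether at C7, hydrogen at C8, hydroxyl at C8a and the masked formyl group at C4a. No stereocentre is created, the C4 epimers of 17 converge because that carbon becomes aromatic, and the remote side-chain stereocentre is not involved. The step needs outward rotation of the methoxy group and ring opening faster than a [3,3] shift of the allyl enol ether; donor torquoselectivity should secure the first, and the fully substituted allyl terminus C3' together with the moderate temperature the second, while high dilution suppresses capture of the ketene by product phenol.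

Step 12
Reactants: 18 2-(diethoxymethyl)-5-{[(2E,4R)-3,7-dimethyl-4,7-bis(triethylsilyloxy)oct-2-en-1-yl]oxy}-4-methoxyphenol
Product: 19 4-{[(2E,4R)-3,7-dimethyl-4,7-bis(triethylsilyloxy)oct-2-en-1-yl]oxy}-2-hydroxy-5-methoxybenzaldehyde
Conditions: SiO2, 10% aq. oxalic acid (cat.), CH2Cl2, rt
Reagents that add atoms: water, O
Why: Acetal hydrolysis is made exceptionally easy by the ortho hydroxyl and para alkoxy donors, so wet silica with a trace of oxalic acid suffices and the triethylsilyl ethers survive.

Step 13
Reactants: 19 4-{[(2E,4R)-3,7-dimethyl-4,7-bis(triethylsilyloxy)oct-2-en-1-yl]oxy}-2-hydroxy-5-methoxybenzaldehyde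
Product: 21 7-{[(2E,4R)-3,7-dimethyl-4,7-bis(triethylsilyloxy)oct-2-en-1-yl]oxy}-6-methoxy-2H-chromen-2-one, via aryl phosphoranylideneacetate 20 (not isolated)
Conditions: Ph3P=C=C=O (1.2 equiv), PhMe, 80 °C
Reagents that add atoms: (triphenylphosphoranylidene)ketene, O=C=C=P(c1ccccc1)(c1ccccc1)c1ccccc1
Why: The phenol adds across the cumulated ylide to give an aryl ester ylide that closes by intramolecular Wittig reaction onto the ortho aldehyde (Bestmann coumarin synthesis), the six-membered ring enforcing the cis C3=C4 bond at a temperature far below that of a Claisen shift of the aryl allyl ether.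

Step 14
Reactants: 21 7-{[(2E,4R)-3,7-dimethyl-4,7-bis(triethylsilyloxy)oct-2-en-1-yl]oxy}-6-methoxy-2H-chromen-2-one
Product: 22 7-{[(2E,4R)-4,7-dihydroxy-3,7-dimethyloct-2-en-1-yl]oxy}-6-methoxy-2H-chromen-2-one (CNP0197418.1)
Conditions: HF·pyridine, pyridine, THF, 0 °C to rt
Reagents that add atoms: none
Why: Fluoride-driven Si–O cleavage under buffered conditions removes both triethylsilyl ethers and leaves the lactone, the aryl allyl ether and the allylic stereocentre intact.

Compound list
1 | (R)-5-oxotetrahydrofuran-2-carboxylic acid | OC(=O)[C@H]1CCC(=O)O1 | starting material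
2 | (R)-N-methoxy-N-methyl-5-oxotetrahydrofuran-2-carboxamide | CON(C)C(=O)[C@H]1CCC(=O)O1 | intermediate
3 | (3R)-3,6-dihydroxy-6-methylheptan-2-one | CC(=O)[C@H](O)CCC(C)(C)O | intermediate
4 | (3R)-6-methyl-3,6-bis(triethylsilyloxy)heptan-2-one | CC(=O)[C@H](O[Si](CC)(CC)CC)CCC(C)(C)O[Si](CC)(CC)CC | intermediate
5 | ethyl (2E,4R)-3,7-dimethyl-4,7-bis(triethylsilyloxy)oct-2-enoate | CCOC(=O)/C=C(\C)[C@H](O[Si](CC)(CC)CC)CCC(C)(C)O[Si](CC)(CC)CC | intermediate
6 | (2E,4R)-3,7-dimethyl-4,7-bis(triethylsilyloxy)oct-2-en-1-ol | OC/C=C(\C)[C@H](O[Si](CC)(CC)CC)CCC(C)(C)O[Si](CC)(CC)CC | intermediate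
7 | diisopropyl squarate (3,4-diisopropoxycyclobut-3-ene-1,2-dione) | CC(C)OC1=C(OC(C)C)C(=O)C1=O | starting material
8 | 4-hydroxy-2,3-diisopropoxycyclobut-2-en-1-one (racemic; not isolated) | CC(C)OC1=C(OC(C)C)C(O)C1=O | intermediate
9 | 3-isopropoxycyclobut-3-ene-1,2-dione | CC(C)OC1=CC(=O)C1=O | intermediate
10 | 3-hydroxycyclobut-3-ene-1,2-dione (semisquaric acid) | OC1=CC(=O)C1=O | intermediate
11 | 3-chlorocyclobut-3-ene-1,2-dione (semisquaric chloride; not isolated) | ClC1=CC(=O)C1=O | intermediate
12 | 3-{[(2E,4R)-3,7-dimethyl-4,7-bis(triethylsilyloxy)oct-2-en-1-yl]oxy}cyclobut-3-ene-1,2-dione | O=C1C=C(OC/C=C(\C)[C@H](O[Si](CC)(CC)CC)CCC(C)(C)O[Si](CC)(CC)CC)C1=O | intermediate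
13 | 3,3-diethoxyprop-1-yne | C#CC(OCC)OCC | starting material
14 | (E)-tributyl(3,3-diethoxyprop-1-en-1-yl)stannane | CCCC[Sn](CCCC)(CCCC)/C=C/C(OCC)OCC | intermediate
15 | (E)-(3,3-diethoxyprop-1-en-1-yl)lithium (not isolated) | [Li]/C=C/C(OCC)OCC | intermediate
16 | lithium 1-[(1E)-3,3-diethoxyprop-1-en-1-yl]-2-{[(2E,4R)-3,7-dimethyl-4,7-bis(triethylsilyloxy)oct-2-en-1-yl]oxy}-4-oxocyclobut-2-en-1-olate (both epimers; not isolated) | CCOC(OCC)/C=C/C1(O[Li])C(=O)C=C1OC/C=C(\C)[C@H](O[Si](CC)(CC)CC)CCC(C)(C)O[Si](CC)(CC)CC | intermediate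
17 | 4-[(1E)-3,3-diethoxyprop-1-en-1-yl]-3-{[(2E,4R)-3,7-dimethyl-4,7-bis(triethylsilyloxy)oct-2-en-1-yl]oxy}-4-methoxycyclobut-2-en-1-one (both C4 epimers) | CCOC(OCC)/C=C/C1(OC)C(=O)C=C1OC/C=C(\C)[C@H](O[Si](CC)(CC)CC)CCC(C)(C)O[Si](CC)(CC)CC | intermediate
18 | 2-(diethoxymethyl)-5-{[(2E,4R)-3,7-dimethyl-4,7-bis(triethylsilyloxy)oct-2-en-1-yl]oxy}-4-methoxyphenol | CCOC(OCC)c1cc(OC)c(OC/C=C(\C)[C@H](O[Si](CC)(CC)CC)CCC(C)(C)O[Si](CC)(CC)CC)cc1O | intermediate
19 | 4-{[(2E,4R)-3,7-dimethyl-4,7-bis(triethylsilyloxy)oct-2-en-1-yl]oxy}-2-hydroxy-5-methoxybenzaldehyde | O=Cc1cc(OC)c(OC/C=C(\C)[C@H](O[Si](CC)(CC)CC)CCC(C)(C)O[Si](CC)(CC)CC)cc1O | intermediate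
20 | 5-{[(2E,4R)-3,7-dimethyl-4,7-bis(triethylsilyloxy)oct-2-en-1-yl]oxy}-2-formyl-4-methoxyphenyl 2-(triphenylphosphoranylidene)acetate (not isolated) | O=Cc1cc(OC)c(OC/C=C(\C)[C@H](O[Si](CC)(CC)CC)CCC(C)(C)O[Si](CC)(CC)CC)cc1OC(=O)C=P(c2ccccc2)(c2ccccc2)c2ccccc2 | intermediate
21 | 7-{[(2E,4R)-3,7-dimethyl-4,7-bis(triethylsilyloxy)oct-2-en-1-yl]oxy}-6-methoxy-2H-chromen-2-one | COc1cc2ccc(=O)oc2cc1OC/C=C(\C)[C@H](O[Si](CC)(CC)CC)CCC(C)(C)O[Si](CC)(CC)CC | intermediate
22 | 7-{[(2E,4R)-4,7-dihydroxy-3,7-dimethyloct-2-en-1-yl]oxy}-6-methoxy-2H-chromen-2-one | COc1cc2ccc(=O)oc2cc1OC/C=C(\C)[C@H](O)CCC(C)(C)O | target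

Total step count: 14. Longest linear sequence: 11 steps (steps 1–5, 8, 10–14).

Steps most likely to fail

Step 11. The allyl enol ether could undergo a [3,3] shift or heterolysis before the four-membered ring opens. The ketene could also be intercepted by product phenol, and the ortho-hydroxy acetal could lose ethanol under the thermal conditions and oligomerise. The fallback gives up the ring expansion and attaches the side chain to a preformed coumarin. It sets out from alcohol 6 and returns at 21. Bromination of 6 under neutral conditions (CBr4, PPh3, 2,6-lutidine, CH2Cl2, −20 °C) should give (2E,4R)-1-bromo-3,7-dimethyl-4,7-bis(triethylsilyloxy)oct-2-ene F1. Williamson alkylation of commercial scopoletin (7-hydroxy-6-methoxycoumarin, COc1cc2ccc(=O)oc2cc1O) with F1 (K2CO3, DMF, rt) should then give 21, which continues with step 14.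

Step 8. The activated ester is an allyl ester of a strong vinylogous acid, so ionisation or chloride displacement at the allylic C–O bond, acid-induced loss of a silyl group, or decomposition of the acid chloride before it meets the alcohol could erode the coupling. The fallback replaces acid-chloride chemistry by direct alkoxy exchange. It sets out from isopropyl semisquarate 9 and alcohol 6 and returns at 12. The two are warmed in toluene at 40–60 °C under reduced pressure so that isopropanol is stripped and the vinylogous transesterification at C3 is driven forward, with catalytic Zn(OTf)2 only if needed. Step 7 is then not required, and no compound outside the list is made (F0).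

Step 4. The olefination could show poor E/Z selectivity at the new trisubstituted alkene, and enolisation toward the silyloxy-bearing carbon could erode the stereocentre. The fallback fixes the geometry by syn-carbometalation instead of olefination. It sets out from ketone 4 and returns at 6. Kinetic enolisation at the methyl group (LiN(i-Pr)2, THF, −78 °C) and trapping with ClP(O)(OEt)2 should give diethyl (3R)-6-methyl-3,6-bis(triethylsilyloxy)hept-1-en-2-yl phosphate F2. Elimination with excess LiN(i-Pr)2 should give (3R)-6-methyl-3,6-bis(triethylsilyloxy)hept-1-yne F3. Zirconium-catalysed methylalumination (Me3Al, Cp2ZrCl2 cat., CH2Cl2, Negishi carboalumination), conversion of the alkenylalane to its ate complex with n-BuLi and trapping with paraformaldehyde should give 6 directly. The syn addition places methyl and CH2OH cis, which is the E geometry required; step 5 is then not needed.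

Further compounds
F1 | step 11 | (2E,4R)-1-bromo-3,7-dimethyl-4,7-bis(triethylsilyloxy)oct-2-ene | BrC/C=C(\C)[C@H](O[Si](CC)(CC)CC)CCC(C)(C)O[Si](CC)(CC)CC
F0 | step 8 | none | none
F2 | step 4 | diethyl (3R)-6-methyl-3,6-bis(triethylsilyloxy)hept-1-en-2-yl phosphate | C=C(OP(=O)(OCC)OCC)[C@H](O[Si](CC)(CC)CC)CCC(C)(C)O[Si](CC)(CC)CC
F3 | step 4 | (3R)-6-methyl-3,6-bis(triethylsilyloxy)hept-1-yne | C#C[C@H](O[Si](CC)(CC)CC)CCC(C)(C)O[Si](CC)(CC)CC
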